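The constants used here are those of an exercise; the result is computed.

The trap in repeating this run is to watch the starting material creep down and answer with more gas, so the first thing to reckon is how much target any gas supply can give.

starting material 0.050 M; gas phase 4.3 mM (held); protic impurity 0.0150 M; time 30 h

    dissolved gas + protic impurity → quenched reagent (k1 = 22.5 M⁻¹ h⁻¹)
    starting material + dissolved gas → target (k2 = 83.4 M⁻¹ h⁻¹)
    2 dissolved gas → self-condensation product (k3 = 35.3 M⁻¹ h⁻¹)
    dissolved gas + target → over-reacted product (k4 = 3.69 M⁻¹ h⁻¹)
    gas phase ⇌ dissolved gas, rate k5*(csat - [dissolved gas]) (k5 = 0.860 h⁻¹, csat = 4.3 mM)

- for a step with 2 of a species take k times the square, and two of it per event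
- at the start none of the gas is dissolved
- run time (flask): 30 h

- summer: doubling the transfer coefficient of step 5, all else as stated
- dusk: doubling the saturation concentration of gas phase, all else as stated

* the target standing at 30 h, as a percentage of the starting material charged
* concentration of dissolved gas in solution at 8.0 h, in percent of saturation
* the change that raises the amount of target at 30 h, in percent of the starting material charged most ("none" if none brings more than 2 percentage points) (summer / dusk / none)
* amount of target at 30 h, in percent of the starting material charged, after dusk

1. My own reckoning starts from steps 2 and 4, which both run at a rate proportional to dissolved gas, so dividing one by the other cancels the gas concentration. Let a be the fraction of starting material left, P the target as a fraction of the charge, and s = k4/k2 = 0.0442, the selectivity factor.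

2. Then P = (a^s − a)/(1 − s), a curve in a with time gone from it. It peaks where P = a/s, and there P = a^s.

3. Iterating from P = 1 gives a = 4.42 % and P = 87.1 %. Going round once more gives a = 3.85 % and P = 86.6 %. This peak is the yield ceiling, reached with 3.83 % of the starting material left.

4. Step 5 can deliver at most 222 % of the charge by 30 h into a solution kept empty, but that bound on supply does not say where on the curve the flask stands at 30 h. Summer and dusk leave s as it is, so both changes stay on this curve and under the same ceiling. My decision is to change neither transfer nor saturation and to watch the starting material. My reckoning gives the ceiling, not the values asked for at 8.0 h or after dusk.

5. The forecast gives 86 % for the target, 22.7 % of saturation, none as the best change and 68 % after dusk, on the ground that “neither improves the yield”.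

6. The simulation gives 86.2 %, 22.6 %, none and 68.0 %. Summer moves the target by −7.3 percentage points and dusk by −18 points.

The flask at 30 h holds 2.34 % of its starting material, less than the peak point, and its target stands 0.40 points under the ceiling, a gap smaller than 2 points. Part of the reason the flask still holds this much target at 30 h is the slowness of the way of gas phase across to dissolved gas, together with the hour of the reading: the run with fast transfer holds 65.1 % against 86.2 %, and the flask read at 300 h holds 3.55 %. For the neighbour flask read at 12 h, with 41 % of the starting material left, the curve gives 57.7 %, and that flask reads 57.6 %.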